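The constants were set for the occasion.

Going from 100 °C to 120 °C speeds the coupling that makes target by a factor of 4.4, and I wanted to know what that buys in a run of 6.0 h.

| setting | north-west | east | south |
|---|---|---|---|
| starting material | 1.0 M | 1.0 M | 1.0 M |
| partner | 1.50 equiv | 1.50 equiv | 1.50 equiv |
| protic impurity | 0.0200 M | 0.0200 M | 0.0200 M |
| temperature | 120 °C | 100 °C |  |
| time | 6.0 h | 6.0 h | 6.0 h |
| remark |  |  | at 120 °C until 80 min, from then on at 100 °C |

* the flask with the highest amount of target, in percent of the starting material charged ("all alike" if they lie within 1.5 percentage points) (north-west / east / south / all alike)
* final target, as a percentage of the starting material charged, in north-west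
* final target, as a percentage of the starting material charged, in east
* final target, as a percentage of the starting material charged, in south

    partner ⇌ dormant form (K1 = 0.14, k1 = 0.106 h⁻¹, Ea1 = 118 kJ mol⁻¹, ΔH1 = −56.0 kJ mol⁻¹)
    2 second intermediate → homo product (k2 = 0.465 L mol⁻¹ h⁻¹, Ea2 = 98.0 kJ mol⁻¹)
    partner + protic impurity → quenched reagent (k3 = 2.68 L mol⁻¹ h⁻¹, Ea3 = 74.0 kJ mol⁻¹)
    partner → second intermediate (k4 = 0.270 h⁻¹, Ea4 = 130 kJ mol⁻¹)
    starting material → open intermediate (k5 = 0.421 h⁻¹, Ea5 = 119 kJ mol⁻¹)
    open intermediate + second intermediate → target (k6 = 0.341 L mol⁻¹ h⁻¹, Ea6 = 91.0 kJ mol⁻¹)
    (constants at 100 °C)

- two of one species on the left: rate k times its square, two consumed each time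
- the constants hold at 100 °C; other temperatures follow from the activation energies and enthalpies

Second intermediate has two exits: with open intermediate to target, or with itself to homo product. I froze the ratio of those exits at equal concentrations. This ratio ρ, twice the homo constant over the cross constant, is the second intermediate lost to homo product per unit lost to target, a selectivity factor. It is 2.73 at 100 °C and 3.06 at 120 °C, since the two activation energies differ by 7.00 kJ mol⁻¹.

The supply per starting material is u, the partner equivalents less what the protic impurity can quench, so u is 1.48. Suppose both intermediates appeared at once. Dividing one rate by the other and integrating leaves open intermediate, as a fraction of its charge, at (1+(ρ−1)u) raised to the power −1/(ρ−1). Real release is spread out, and homo coupling goes with the square of second intermediate. I took the burst figure as an expected floor, not a proven bound: north-west should end above 49.3 %.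

One number was not enough, because ρ says nothing about whether a flask finishes. For that I counted coupling time constants in the run, θ = k6·cA·t, with k6 the cross constant at the flask's temperature, summed piece by piece in south, and cA the charge of starting material. This gave 9.10 in north-west, 3.61 in south and 2.05 in east. My choice was therefore north-west, with the largest count. In east the partner empties with a time constant of 4.22 h against the 6.0 h run, too close for a finish, so the floor does not apply there. I put no figure on east or south.

The forecast named north-west, with 57 %, 33 % and 50 % for north-west, east and south, “based on a rough hand estimate rather than a full calculation”.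

The simulation gave 57.3 % in north-west, 32.5 % in east and 50.4 % in south, so north-west led, and north-west stood above my floor. A neighbour flask like north-west but with 2.50 equiv of partner keeps ρ at 3.06 and raises u to 2.48, which puts its floor at 58.5 %. That floor is 9.2 percentage points above north-west's. The neighbour gave 69.5 %, up 12 points on north-west and above its floor. At its end the neighbour held 0 % of starting material and 30.5 % as open intermediate.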